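The constants came last for me; I began with a count of ends, which needs none. Each link uses one first end group and one second end group, so it removes two ends, and a chain counts once for every two ends left. The average length is therefore the ends charged over the ends left, and the ends left are the ends charged less twice [links]. For cedar the ends charged are 0.200 M, and for larch 0.150 M.

| setting | Saturday's | Friday's | cedar | larch |
|---|---|---|---|---|
| first end groups | 0.056 M | 0.13 M | 0.10 M | 0.050 M |
| second end groups | 0.10 M | 0.10 M | 0.100 M | 0.100 M |
| remark | run made earlier | run made earlier |  |  |
| time |  |  | 3.0 h | 3.0 h |

| run | time / min | links / % |
|---|---|---|
| Saturday's | 20.0 | 23 |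
| Saturday's | 40.0 | 38 |
| Saturday's | 60.0 | 47 |
| Saturday's | 80.0 | 53 |
| Saturday's | 120 | 58 |
| Friday's | 8.00 | 8 |
| Friday's | 25.0 | 23 |
| Friday's | 40.0 | 32 |
| Friday's | 60.0 | 34 |
| Friday's | 90.0 | 44 |
| Friday's | 120 | 44 |

(each reading ± 2 percentage points)

- each molecule carries two end groups: a chain counts once for every two ends that are left, dead ends included; the units are half of the end groups of the two monomers charged

- which of the two ends with the longer chains by the average number of monomer units in a chain (unreacted monomers counted as chains of one) ("neither" if they lie within 10%) (cedar / larch / neither)
- average number of monomer units in a chain (unreacted monomers counted as chains of one) at the end, cedar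
- average number of monomer units in a chain (unreacted monomers counted as chains of one) at the end, larch

I kept a ledger of the limiting reagent. In Friday's flask that was the second end groups: of 0.10 M charged, links held 0.0572 M at the last reading, and 0.0428 M stood elsewhere, which the readings could not split. In Saturday's flask it was the first end groups: of 0.056 M charged, links held 0.0325 M, and 0.0235 M stood outside links.

Between these two flasks, each added first end group booked 0.334 of a link. From that slope I entered 0.0472 M of links for cedar and 0.0305 M for larch. The lengths came to 1.89 and 1.68, cedar ahead. Saturday's last two readings were 53% and 58%, Friday's 44% and 44%, so I could not tell whether links would still move by 3.0 h.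

The forecast named cedar, with 1.95 and 1.67, on the ground that “Both new runs should be essentially at their plateaus by 3 h”. Its lengths differ slightly from mine, but it chose the same flask.

The flask gave cedar: 2.35 in cedar and 1.83 in larch.

    first end groups + second end groups ⇌ links (K = 99.2 /M, k = 8.57 /M/h)
    second end groups → decomposed reagent (k = 0.184 /h)

Cedar's links stood at 0.0574 M at 3.00 h, against the forecast's 0.049 M, and the ends charged turn that into a length of 2.35. The smaller charge of first end groups is the main reason larch ended at 1.83: the same flask with cedar's charge gave 2.35. One more flask, like larch but charged with 0.20 M of first end groups, held 39.7% of that charge as links, and the count of ends gave it a length of 2.12.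

The readings stem from a simulated flask for substances that don't exist, and the scatter is random.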